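## Retrosynthetic overview

1. Target ⇒ artocarpin + O2: the last step forms the aryl ether C–O bond (closing the oxepine), the C–OOH bond and the stereocentre together.
2. Artocarpin ⇒ 6-bromo-3-prenylflavone triol + (E)-3-methylbut-1-enyl boronate (Suzuki–Miyaura), after chelation-controlled 5-O-demethylation.
3. Bromo-prenylflavone ⇒ 1,3-diketone + prenyl bromide; cyclodehydration closes the pyranone (C–O bond) and the same acid removes the MOM groups.
4. 1,3-Diketone ⇒ 3-bromo-6-hydroxy-2,4-dimethoxyacetophenone (Fries acetylation of 4-bromo-3,5-dimethoxyphenol, which fixes Br at the future C-6) + methyl 2,4-bis(methoxymethoxy)benzoate (Claisen).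
5. Ring order: rings A and B come from the two arenes, pyranone ring C is closed in step 4, the oxepine ring last in step 7.

Assumption: 4-bromo-3,5-dimethoxyphenol and the pinacol ester of (E)-3-methylbut-1-enylboronic acid are bought as catalogue items; the stereocentre of the target reads as (S) from the SMILES.

## Route

Step 1
Reactants: 1 methyl 2,4-dihydroxybenzoate
Product: 2 methyl 2,4-bis(methoxymethoxy)benzoate
Conditions: NaH (2.6 equiv), MOMCl (2.6 equiv), DMF, 0 → 23 °C
Reagents that add atoms: chloromethyl methyl ether, COCCl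
Why: Double O-alkylation of the phenoxides (MOM ether formation) masks both ring B phenols, so the ester survives the strong base of step 3 and ring B cannot compete in the ring closure of step 4.

Step 2
Reactants: 3 4-bromo-3,5-dimethoxyphenol
Product: 5 1-(3-bromo-6-hydroxy-2,4-dimethoxyphenyl)ethan-1-one, via aryl acetate 4 (not isolated)
Conditions: Ac2O (1.5 equiv), BF3·OEt2 (3 equiv), 85 °C; then H2O, 60 °C
Reagents that add atoms: acetic anhydride, CC(=O)OC(C)=O
Why: O-acetylation followed by BF3-mediated Fries rearrangement puts the acetyl group ortho to OH (para is blocked by Br, the two ortho sites are equivalent), so one regioisomer forms with Br between the two methoxy groups, the future C-6.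

Step 3
Reactants: 5 1-(3-bromo-6-hydroxy-2,4-dimethoxyphenyl)ethan-1-one; 2 methyl 2,4-bis(methoxymethoxy)benzoate
Product: 6 1-(3-bromo-6-hydroxy-2,4-dimethoxyphenyl)-3-[2,4-bis(methoxymethoxy)phenyl]propane-1,3-dione
Conditions: LiN(SiMe3)2 (3.2 equiv), THF, −78 → 23 °C; then aq. HCl
Reagents that add atoms: none
Why: Crossed Claisen condensation of the phenoxide/enolate dianion of the methyl ketone with the non-enolisable aryl ester, driven by deprotonation of the 1,3-diketone by the third equivalent of base.

Step 4
Reactants: 6 the 1,3-diketone; 7 1-bromo-3-methylbut-2-ene (prenyl bromide)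
Product: 10 6-bromo-2-(2,4-dihydroxyphenyl)-5,7-dimethoxy-3-(3-methylbut-2-en-1-yl)-4H-chromen-4-one, via C-prenyl diketone 8 (not isolated), via MOM-protected flavone 9 (not isolated)
Conditions: K2CO3 (1.5 equiv), acetone, 56 °C; filter, evaporate; then HCl (1.25 M in MeOH), 45 °C
Reagents that add atoms: none
Why: C-alkylation of the soft β-diketonate at its central carbon (the only phenol on ring A is chelated), then acid-catalysed cyclodehydration (flavone synthesis, pyranone C–O bond) through that single free phenol while ring B is still MOM-masked, then acetal exchange with methanol removes both MOM groups.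

Step 5
Reactants: 10 the 5,7-dimethoxy bromoflavone
Product: 11 6-bromo-2-(2,4-dihydroxyphenyl)-5-hydroxy-7-methoxy-3-(3-methylbut-2-en-1-yl)-4H-chromen-4-one
Conditions: MgI2 (4 equiv), THF, 55 °C; then 1 M HCl, 0 °C
Reagents that add atoms: none
Why: Chelation-controlled O-demethylation: magnesium bridges the C-4 carbonyl and the 5-OMe (twisted out of plane by the neighbouring Br) and iodide removes that methyl by SN2, while the unchelated 7-OMe stays and the non-protic medium spares the prenyl alkene.

Step 6
Reactants: 11 the 5-hydroxy bromoflavone; 12 4,4,5,5-tetramethyl-2-[(E)-3-methylbut-1-en-1-yl]-1,3,2-dioxaborolane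
Product: 13 artocarpin, 2-(2,4-dihydroxyphenyl)-5-hydroxy-7-methoxy-6-[(E)-3-methylbut-1-en-1-yl]-3-(3-methylbut-2-en-1-yl)-4H-chromen-4-one
Conditions: Pd(OAc)2 (5 mol%), SPhos (10 mol%), K3PO4 (4 equiv), dioxane/H2O 5:1, 90 °C
Reagents that add atoms: none
Why: Suzuki–Miyaura coupling with a bulky electron-rich biaryl phosphine (SPhos, 2-dicyclohexylphosphino-2',6'-dimethoxybiphenyl) to force oxidative addition into the hindered, electron-rich bromide; the coupling is stereoretentive, so the E geometry comes from the boronate.

Step 7
Reactants: 13 artocarpin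
Product: 14 the target, the (S)-oxepinoflavone hydroperoxide (artocarpin with O-2' bonded to C-2 of the former prenyl chain and OOH on its C-3)
Conditions: Sc(OTf)3 (10 mol%), tBu-PyBox (12 mol%, the enantiomer that gives 14), 2,6-di-tert-butyl-4-methylpyridine (10 mol%), O2 (1 atm), CH2Cl2, 427 nm LED, −40 °C
Reagents that add atoms: dioxygen, O=O
Why: Proposed new method: enantioselective, Lewis-acid-templated photo-oxidative cycloetherification–hydroperoxidation – the trivalent scandium complex of the ligand (2,6-bis[4-tert-butyl-4,5-dihydrooxazol-2-yl]pyridine) binds the 5-OH/4-C=O chelate of 13 and shifts its absorption into the visible so that only the chiral complex is excited at 427 nm; the excited chromenone takes an electron from the C-3 prenyl π-bond, O-2'–H adds 7-exo to the less substituted alkene carbon inside the chiral pocket (the tert-butyl groups screen one face next to C-3, so the chain folds to the open face; the ligand enantiomer is chosen to deliver the new C–O stereocentre as (S), and the sense is checked on the first run), the tertiary radical is trapped by triplet O2, and back electron transfer plus protonation gives the C–OOH group and frees the catalyst; the closest known reaction type is the uncatalysed, racemic photo-oxidative cyclisation of 3-prenyl-2'-hydroxyflavones to oxepine hydroperoxides, combined with chiral Lewis-acid chromophore activation as used in enantioselective photoreactions of 2'-hydroxychalcones.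

## Compound list

1 | methyl 2,4-dihydroxybenzoate | COC(=O)c1ccc(O)cc1O | starting material
2 | methyl 2,4-bis(methoxymethoxy)benzoate | COCOc1ccc(C(=O)OC)c(OCOC)c1 | intermediate
3 | 4-bromo-3,5-dimethoxyphenol | COc1cc(O)cc(OC)c1Br | starting material
4 | 4-bromo-3,5-dimethoxyphenyl acetate | CC(=O)Oc1cc(OC)c(Br)c(OC)c1 | intermediate
5 | 1-(3-bromo-6-hydroxy-2,4-dimethoxyphenyl)ethan-1-one | CC(=O)c1c(O)cc(OC)c(Br)c1OC | intermediate
6 | 1-(3-bromo-6-hydroxy-2,4-dimethoxyphenyl)-3-[2,4-bis(methoxymethoxy)phenyl]propane-1,3-dione (drawn as the diketo form) | COCOc1ccc(C(=O)CC(=O)c2c(O)cc(OC)c(Br)c2OC)c(OCOC)c1 | intermediate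
7 | 1-bromo-3-methylbut-2-ene (prenyl bromide) | CC(C)=CCBr | starting material
8 | 1-(3-bromo-6-hydroxy-2,4-dimethoxyphenyl)-3-[2,4-bis(methoxymethoxy)phenyl]-2-(3-methylbut-2-en-1-yl)propane-1,3-dione (racemic at C-2, centre lost on cyclisation) | COCOc1ccc(C(=O)C(CC=C(C)C)C(=O)c2c(O)cc(OC)c(Br)c2OC)c(OCOC)c1 | intermediate
9 | 6-bromo-2-[2,4-bis(methoxymethoxy)phenyl]-5,7-dimethoxy-3-(3-methylbut-2-en-1-yl)-4H-chromen-4-one | COCOc1ccc(-c2oc3cc(OC)c(Br)c(OC)c3c(=O)c2CC=C(C)C)c(OCOC)c1 | intermediate
10 | 6-bromo-2-(2,4-dihydroxyphenyl)-5,7-dimethoxy-3-(3-methylbut-2-en-1-yl)-4H-chromen-4-one | COc1cc2oc(-c3ccc(O)cc3O)c(CC=C(C)C)c(=O)c2c(OC)c1Br | intermediate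
11 | 6-bromo-2-(2,4-dihydroxyphenyl)-5-hydroxy-7-methoxy-3-(3-methylbut-2-en-1-yl)-4H-chromen-4-one | COc1cc2oc(-c3ccc(O)cc3O)c(CC=C(C)C)c(=O)c2c(O)c1Br | intermediate
12 | 4,4,5,5-tetramethyl-2-[(E)-3-methylbut-1-en-1-yl]-1,3,2-dioxaborolane | CC(C)/C=C/B1OC(C)(C)C(C)(C)O1 | starting material
13 | artocarpin, 2-(2,4-dihydroxyphenyl)-5-hydroxy-7-methoxy-6-[(E)-3-methylbut-1-en-1-yl]-3-(3-methylbut-2-en-1-yl)-4H-chromen-4-one | COc1cc2oc(-c3ccc(O)cc3O)c(CC=C(C)C)c(=O)c2c(O)c1/C=C/C(C)C | intermediate
14 | CNP0171472.1: artocarpin in which O-2' is bonded to C-2 of the former prenyl chain (seven-membered dihydro-oxepine fused across C-2/C-3 of the chromenone and C-1'/C-2' of ring B); that carbon is (S) and carries a 2-hydroperoxypropan-2-yl group; 5-OH, 7-OMe, 4'-OH and the (E)-3-methylbut-1-enyl group at C-6 are unchanged | COc1cc2oc3c(c(=O)c2c(O)c1/C=C/C(C)C)C[C@@H](C(C)(C)OO)Oc1cc(O)ccc1-3 | target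

## Step count and risks

Total steps: 7. Longest linear sequence: 6 (steps 2 to 7 from compound 3; step 1 is a one-step branch).

The three steps most likely to fail:

**Step 4 (C-prenylation, ring closure and MOM removal in one operation).** The risks are O-alkylation of the diketonate and acid damage to the prenyl group next to the freed 2'-OH. The fallback sets out from 5 and comes back at 10. It reverses the order of the two C–C bond formations and separates ring closure from deprotection. Compound 5 is α-prenylated as its dianion (LiN(SiMe3)2 2.2 equiv, THF, −78 °C, then 7) to give 1-(3-bromo-6-hydroxy-2,4-dimethoxyphenyl)-5-methylhex-4-en-1-one F1. Claisen condensation of F1 with 2 (LiN(SiMe3)2, THF) gives 8 directly, with no O- versus C-alkylation question. Compound 8 is cyclised with NaOAc in AcOH at 100 °C, which leaves the MOM ethers on, and 9 is isolated. The MOM groups are then removed in a step optimised on its own (HCl in MeOH at 20 °C), giving 10.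

**Step 6 (Suzuki coupling of a hindered, electron-rich bromide carrying three free phenols).** The risks are slow oxidative addition next to the chelated phenoxide and protodebromination. The fallback sets out from 11 and comes back at 13. A protecting-group detour takes the phenoxides out of the coupling. Compound 11 is peracetylated (Ac2O, pyridine, DMAP, 40 °C) to 5-acetoxy-2-(2,4-diacetoxyphenyl)-6-bromo-7-methoxy-3-(3-methylbut-2-en-1-yl)-4H-chromen-4-one F2, a less electron-rich bromide. F2 is coupled with 12 (Pd(OAc)2, SPhos, K3PO4, toluene with 2% water, 80 °C) to artocarpin triacetate F3. K2CO3 in MeOH at 0 °C removes the three acetates and returns 13.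

**Step 7 (the proposed new step).** The risks are low enantioselectivity, E/Z isomerisation of the styrene under irradiation, and singlet-oxygen ene products at the prenyl group. The fallback uses known chemistry; it sets out from 13 and comes back at 14. The chiral Lewis acid is dropped and the uncatalysed photo-oxidative cyclisation of the 3-prenyl-2'-hydroxyflavone is run (365 nm, CHCl3, O2, 20 °C). This gives the racemate, that is 14 and its mirror image, the (R)-hydroperoxide F4. The two are separated by preparative HPLC on a chiral stationary phase (amylose tris(3,5-dimethylphenylcarbamate), hexane/iPrOH), and 14 is identified by its ECD spectrum. Stereocontrol then comes from resolution instead of catalysis, at the cost of half the material.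

## Further compounds

F1 | step 4 | 1-(3-bromo-6-hydroxy-2,4-dimethoxyphenyl)-5-methylhex-4-en-1-one | CC(C)=CCCC(=O)c1c(O)cc(OC)c(Br)c1OC
F2 | step 6 | 5-acetoxy-2-(2,4-diacetoxyphenyl)-6-bromo-7-methoxy-3-(3-methylbut-2-en-1-yl)-4H-chromen-4-one | COc1cc2oc(-c3ccc(OC(C)=O)cc3OC(C)=O)c(CC=C(C)C)c(=O)c2c(OC(C)=O)c1Br
F3 | step 6 | artocarpin triacetate, 5-acetoxy-2-(2,4-diacetoxyphenyl)-7-methoxy-6-[(E)-3-methylbut-1-en-1-yl]-3-(3-methylbut-2-en-1-yl)-4H-chromen-4-one | COc1cc2oc(-c3ccc(OC(C)=O)cc3OC(C)=O)c(CC=C(C)C)c(=O)c2c(OC(C)=O)c1/C=C/C(C)C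
F4 | step 7 | (R)-enantiomer of 14 | COc1cc2oc3c(c(=O)c2c(O)c1/C=C/C(C)C)C[C@H](C(C)(C)OO)Oc1cc(O)ccc1-3
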